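The heterocyclic ring C is opened across O1–C2 and C3–C4. This exploits the ortho-oxybenzyl unit O1–C8a–C4a–C4 of ring A, which is the retron of an ortho-quinone methide, and the C2–C3 unit as the enolate carbon and carbonyl of the ring B arylacetic acid. A chiral isothiourea joins the two achiral halves in a formal [4+2], forming both bonds and setting C3; the precursor pair is a phenolic benzyl sulfone and an arylacetic acid. C2 arrives as a lactone carbonyl and is reduced afterwards. The 8-CHO/7-OH pair travels as a benzodioxinone opened by a last DIBAL-H reduction, and the prenyl group grows from the 2'-O-allyl ether.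

Key step: step 7

Remark: compounds 1 (the acetonide of 2,4,6-trihydroxybenzoic acid) and 6 are taken as catalogue chemicals.
Remark: the (2S,3R) isothiourea is assigned to the 3R product from the accepted transition-state model; should the sense prove opposite, the mirror-image catalyst is used and nothing else changes.
Atom numbers of the target (chromane numbering, ring B primed) are used for compounds 12 to 18.

Step 1
Reactants: 1 5,7-dihydroxy-2,2-dimethyl-4H-1,3-benzodioxin-4-one
Product: 2 5-hydroxy-7-methoxy-2,2-dimethyl-4H-1,3-benzodioxin-4-one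
Conditions: MeI (1.1 equiv), K2CO3, acetone, rt
Reagents that add atoms: iodomethane, CI
Why: Williamson O-methylation should be confined to the free, more acidic 7-OH because the 5-OH is held in a hydrogen bond to the ring carbonyl.

Step 2
Reactants: 2 5-hydroxy-7-methoxy-2,2-dimethyl-4H-1,3-benzodioxin-4-one
Product: 3 6-[(dimethylamino)methyl]-5-hydroxy-7-methoxy-2,2-dimethyl-4H-1,3-benzodioxin-4-one
Conditions: CH2=NMe2+ I− (Eschenmoser's salt, 1.2 equiv), Et3N, CH2Cl2, rt
Reagents that add atoms: N,N-dimethylmethyleneiminium iodide, C=[N+](C)C.[I-]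
Why: Phenol Mannich aminomethylation with the preformed iminium ion should occur at C6, the only position ortho to the free 5-OH, through the phenoxide ion pair.

Step 3
Reactants: 3 6-[(dimethylamino)methyl]-5-hydroxy-7-methoxy-2,2-dimethyl-4H-1,3-benzodioxin-4-one
Product: 5 5-hydroxy-7-methoxy-2,2-dimethyl-6-[(4-methylphenyl)sulfonylmethyl]-4H-1,3-benzodioxin-4-one, via trimethylammonium iodide 4 (not isolated)
Conditions: MeI, MeCN, rt; then TolSO2Na, DMF, 60 °C
Reagents that add atoms: sodium 4-methylbenzenesulfinate, Cc1ccc(cc1)S(=O)[O-].[Na+]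
Why: Quaternisation turns the amine into a leaving group, and S-alkylation of the sulfinate (elimination–addition or direct substitution) should give a storable quinone methide precursor.

Step 4
Reactants: 6 2-hydroxy-4-methoxybenzaldehyde
Product: 7 2-(allyloxy)-4-methoxybenzaldehyde
Conditions: allyl bromide, K2CO3, DMF, 50 °C
Reagents that add atoms: allyl bromide, C=CCBr
Why: Williamson etherification of the phenol installs the allyl ether, which serves as protecting group and later as the source of three prenyl carbons.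

Step 5
Reactants: 7 2-(allyloxy)-4-methoxybenzaldehyde
Product: 8 [2-(allyloxy)-4-methoxyphenyl]acetonitrile
Conditions: TosMIC, t-BuOK, DME, −35 °C; then MeOH, 65 °C
Reagents that add atoms: tosylmethyl isocyanide, Cc1ccc(cc1)S(=O)(=O)C[N+]#[C-]
Why: Van Leusen reductive cyanation converts ArCHO into ArCH2CN with one added carbon, and the low-temperature addition followed by methanolysis should avoid oxazole formation.

Step 6
Reactants: 8 [2-(allyloxy)-4-methoxyphenyl]acetonitrile
Product: 9 [2-(allyloxy)-4-methoxyphenyl]acetic acid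
Conditions: KOH, EtOH/H2O, reflux; then HCl (aq)
Reagents that add atoms: potassium hydroxide, [K+].[OH-]; water, O
Why: Alkaline nitrile hydrolysis should leave the aryl allyl and methyl ethers untouched.

Step 7
Reactants: 9 [2-(allyloxy)-4-methoxyphenyl]acetic acid; 5 5-hydroxy-7-methoxy-2,2-dimethyl-6-[(4-methylphenyl)sulfonylmethyl]-4H-1,3-benzodioxin-4-one
Product: 12 (3R)-3-[2-(allyloxy)-4-methoxyphenyl]-5-methoxy-3,4-dihydrocoumarin carrying a fused 2,2-dimethyl-1,3-dioxin-4-one ring C7–O–C(CH3)2–O–C(=O)–C8, via mixed pivalic anhydride 10 (not isolated), via ortho-quinone methide 11 (not isolated)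
Conditions: 9, t-BuCOCl, iPr2NEt, CH2Cl2, 0 °C; then 5, (2S,3R)-3-isopropyl-2-phenyl-3,4-dihydro-2H-benzo[4,5]thiazolo[3,2-a]pyrimidine (HyperBTM, 10 mol %), Cs2CO3, −20 °C to rt
Reagents that add atoms: none
Why: This is an isothiourea-catalysed C(1)-ammonium enolate Michael addition–lactonisation (formal [4+2]), the closest known type being the reaction of in situ activated arylacetic acids with ortho-quinone methides to give 3-aryl-3,4-dihydrocoumarins. The catalyst is N-acylated by 10 and deprotonated to the (Z)-ammonium enolate, while Cs2CO3 induces 1,4-elimination of sulfinate from 5 to give 11. The enolate carbon adds to the exocyclic CH2 of 11 (C3–C4 bond), and the rearomatised phenoxide then closes the lactone on the acyl ammonium carbonyl (O1–C2 bond, 6-exo-trig acyl substitution), releasing the catalyst. C3 is the only new stereocentre and is set by the catalyst: the 1,5-O···S contact fixes the enolate conformation and the pseudoaxial C2-phenyl group blocks one face, so attack on the open face should give 3R. The step needs C-alkylation of the enolate to outrun O-acylation of the phenol of 5 and oligomerisation of 11, which the low stationary concentration of 11 and its push-pull stabilisation by the methoxy and acetal oxygens should secure. The product lactone is epimerisable at C3 and is therefore reduced without delay.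

Step 8
Reactants: 12 (3R)-3-[2-(allyloxy)-4-methoxyphenyl]-5-methoxy-3,4-dihydrocoumarin carrying the fused 2,2-dimethyl-1,3-dioxin-4-one at C7–C8
Product: 13 (3R)-3-[2-(allyloxy)-4-methoxyphenyl]-5-methoxychroman-2-ol carrying the fused 2,2-dimethyl-1,3-dioxin-4-one at C7–C8 (mixture of C2 epimers)
Conditions: iBu2AlH (1.1 equiv), CH2Cl2, −78 °C; then KNaC4H4O6 (aq)
Reagents that add atoms: none
Why: Partial DIBAL-H reduction of a lactone to the lactol should select the unconjugated aryl alkanoate over the conjugated, trioxygenated benzodioxinone carbonyl and does not touch C3.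

Step 9
Reactants: 13 (3R)-3-[2-(allyloxy)-4-methoxyphenyl]-5-methoxychroman-2-ol carrying the fused 2,2-dimethyl-1,3-dioxin-4-one at C7–C8
Product: 14 (3R)-3-[2-(allyloxy)-4-methoxyphenyl]-5-methoxychromane carrying the fused 2,2-dimethyl-1,3-dioxin-4-one at C7–C8
Conditions: Et3SiH, BF3·OEt2, CH2Cl2, −78 to −40 °C
Reagents that add atoms: none
Why: Ionic hydrogenation of the lactol through the cyclic oxocarbenium ion should turn C2 into CH2 with the O1–C2 bond kept and C3 unchanged at low temperature.

Step 10
Reactants: 14 (3R)-3-[2-(allyloxy)-4-methoxyphenyl]-5-methoxychromane carrying the fused 2,2-dimethyl-1,3-dioxin-4-one at C7–C8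
Product: 16 (3R)-3-(3-allyl-2-hydroxy-4-methoxyphenyl)-5-methoxychromane carrying the fused 2,2-dimethyl-1,3-dioxin-4-one at C7–C8, via cyclohexadienone 15 (not isolated)
Conditions: PhNEt2, 190 °C, sealed tube
Reagents that add atoms: none
Why: Aromatic Claisen rearrangement ([3,3]) should deliver the allyl group to C3', the only free ortho position, and free the 2'-OH on tautomerisation.

Step 11
Reactants: 16 (3R)-3-(3-allyl-2-hydroxy-4-methoxyphenyl)-5-methoxychromane carrying the fused 2,2-dimethyl-1,3-dioxin-4-one at C7–C8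
Product: 17 (3R)-3-[2-hydroxy-4-methoxy-3-(3-methylbut-2-en-1-yl)phenyl]-5-methoxychromane carrying the fused 2,2-dimethyl-1,3-dioxin-4-one at C7–C8
Conditions: second-generation Grubbs catalyst (H2IMes)(PCy3)Cl2Ru=CHPh (5 mol %), 2-methyl-2-butene (excess), CH2Cl2, 40 °C
Reagents that add atoms: 2-methyl-2-butene, CC=C(C)C
Why: Olefin cross-metathesis of the terminal alkene with excess 2-methyl-2-butene is a standard conversion of ortho-allylphenols into prenylphenols.

Step 12
Reactants: 17 (3R)-3-[2-hydroxy-4-methoxy-3-(3-methylbut-2-en-1-yl)phenyl]-5-methoxychromane carrying the fused 2,2-dimethyl-1,3-dioxin-4-one at C7–C8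
Product: 18 (3R)-7-hydroxy-3-[2-hydroxy-4-methoxy-3-(3-methylbut-2-en-1-yl)phenyl]-5-methoxychromane-8-carbaldehyde (target)
Conditions: iBu2AlH (4 equiv), CH2Cl2, −78 °C; then KNaC4H4O6 (aq)
Reagents that add atoms: none
Why: DIBAL-H reduction of a 2,2-dimethyl-1,3-benzodioxin-4-one gives an aluminium hemiacetal that collapses on work-up with loss of acetone to the hydrogen-bonded salicylaldehyde, so 7-OH and 8-CHO should be unveiled together without over-reduction.

Compound list
1 | 5,7-dihydroxy-2,2-dimethyl-4H-1,3-benzodioxin-4-one | CC1(C)OC(=O)c2c(O)cc(O)cc2O1 | starting material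
2 | 5-hydroxy-7-methoxy-2,2-dimethyl-4H-1,3-benzodioxin-4-one | CC1(C)OC(=O)c2c(O)cc(OC)cc2O1 | intermediate
3 | 6-[(dimethylamino)methyl]-5-hydroxy-7-methoxy-2,2-dimethyl-4H-1,3-benzodioxin-4-one | CC1(C)OC(=O)c2c(O)c(CN(C)C)c(OC)cc2O1 | intermediate
4 | (5-hydroxy-7-methoxy-2,2-dimethyl-4-oxo-4H-1,3-benzodioxin-6-yl)methyl-trimethylammonium iodide | CC1(C)OC(=O)c2c(O)c(C[N+](C)(C)C)c(OC)cc2O1.[I-] | intermediate (not isolated)
5 | 5-hydroxy-7-methoxy-2,2-dimethyl-6-[(4-methylphenyl)sulfonylmethyl]-4H-1,3-benzodioxin-4-one | CC1(C)OC(=O)c2c(O)c(CS(=O)(=O)c3ccc(C)cc3)c(OC)cc2O1 | intermediate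
6 | 2-hydroxy-4-methoxybenzaldehyde | COc1ccc(C=O)c(O)c1 | starting material
7 | 2-(allyloxy)-4-methoxybenzaldehyde | COc1ccc(C=O)c(OCC=C)c1 | intermediate
8 | [2-(allyloxy)-4-methoxyphenyl]acetonitrile | COc1ccc(CC#N)c(OCC=C)c1 | intermediate
9 | [2-(allyloxy)-4-methoxyphenyl]acetic acid | COc1ccc(CC(=O)O)c(OCC=C)c1 | intermediate
10 | [2-(allyloxy)-4-methoxyphenyl]acetic pivalic anhydride | COc1ccc(CC(=O)OC(=O)C(C)(C)C)c(OCC=C)c1 | intermediate (not isolated)
11 | 7-methoxy-2,2-dimethyl-6-methylidene-4H-1,3-benzodioxine-4,5(6H)-dione (ortho-quinone methide) | CC1(C)OC(=O)C2=C(O1)C=C(OC)C(=C)C2=O | intermediate (not isolated)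
12 | (3R)-3-[2-(allyloxy)-4-methoxyphenyl]-5-methoxy-3,4-dihydrocoumarin carrying the fused 2,2-dimethyl-1,3-dioxin-4-one ring C7–O–C(CH3)2–O–C(=O)–C8 | COc1ccc([C@@H]2C(=O)Oc3c4C(=O)OC(C)(C)Oc4cc(OC)c3C2)c(OCC=C)c1 | intermediate
13 | (3R)-3-[2-(allyloxy)-4-methoxyphenyl]-5-methoxychroman-2-ol carrying the same fused dioxinone, mixture of C2 epimers | COc1ccc([C@@H]2C(O)Oc3c4C(=O)OC(C)(C)Oc4cc(OC)c3C2)c(OCC=C)c1 | intermediate
14 | (3R)-3-[2-(allyloxy)-4-methoxyphenyl]-5-methoxychromane carrying the same fused dioxinone | COc1ccc([C@@H]2COc3c4C(=O)OC(C)(C)Oc4cc(OC)c3C2)c(OCC=C)c1 | intermediate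
15 | 6-allyl-5-methoxycyclohexa-2,4-dien-1-one tautomer of 16 (ring B dearomatised, chromanyl group at C2 of the dienone) | COC1=CC=C([C@@H]2COc3c4C(=O)OC(C)(C)Oc4cc(OC)c3C2)C(=O)C1CC=C | intermediate (not isolated)
16 | (3R)-3-(3-allyl-2-hydroxy-4-methoxyphenyl)-5-methoxychromane carrying the same fused dioxinone | COc1ccc([C@@H]2COc3c4C(=O)OC(C)(C)Oc4cc(OC)c3C2)c(O)c1CC=C | intermediate
17 | (3R)-3-[2-hydroxy-4-methoxy-3-(3-methylbut-2-en-1-yl)phenyl]-5-methoxychromane carrying the same fused dioxinone | COc1ccc([C@@H]2COc3c4C(=O)OC(C)(C)Oc4cc(OC)c3C2)c(O)c1CC=C(C)C | intermediate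
18 | (3R)-7-hydroxy-3-[2-hydroxy-4-methoxy-3-(3-methylbut-2-en-1-yl)phenyl]-5-methoxychromane-8-carbaldehyde | COc1ccc([C@@H]2COc3c(C=O)c(O)cc(OC)c3C2)c(O)c1CC=C(C)C | target

Total step count: 12. Longest linear sequence: 9 steps (steps 1, 2, 3, 7 to 12, or equally steps 4, 5, 6, 7 to 12).

Steps most likely to fail

Step 7. The catalytic cycle may lose facial control through an uncatalysed background reaction, the activated acid may O-acylate the phenol of 5 before the quinone methide forms, the quinone methide may oligomerise, and the base may epimerise the product lactone at C3. The fallback replaces catalyst control by auxiliary control. It sets out from 9, which is converted (t-BuCOCl, Et3N, THF, −20 °C; then lithiated (R)-4-benzyl-1,3-oxazolidin-2-one from n-BuLi) into the N-acyl oxazolidinone F1. Treatment of F1 with NaN(SiMe3)2 (2.1 equiv, THF, −78 to −20 °C) and then 5 should free 11 with the second equivalent of base. The sodium (Z)-enolate is alkylated by 11 on the face away from the benzyl group, as in Evans alkylations with benzylic electrophiles, giving the phenol imide F2. Et3N with catalytic DMAP in CH2Cl2 then closes the lactone with loss of the auxiliary, and the route is rejoined at 12.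

Step 9. The Lewis acid may open the lactol to the hydroxy aldehyde, which is then reduced to the open-chain alcohol, or the oxocarbenium ion may lose the C3 proton to an enol ether and so erode the configuration. The fallback avoids the cation. It sets out from 13, whose open hydroxy-aldehyde tautomer is reduced with NaBH4 (THF/MeOH, −20 °C) to the phenol primary alcohol (diol) F3. Intramolecular Mitsunobu etherification (PPh3, DIAD, THF, 0 °C to rt) of the acidic, chelated phenol with the primary alcohol closes the pyran ring without involving C3, and the route is rejoined at 14.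

Step 10. At 190 °C the late intermediate may degrade, for example by loss of acetone from the benzodioxinone or by allyl migration through the blocked ortho position to the para position. The fallback builds the prenyl group by a lower-temperature rearrangement. It sets out from 14, which is deallylated (Pd(PPh3)4 cat., morpholine, THF, rt) to the phenol F4. O-Alkylation with 3-chloro-3-methylbut-1-yne (DBU, CuCl2 cat., MeCN, 0 °C) gives the 1,1-dimethylpropargyl ether F5. Semi-hydrogenation (H2, Pd/CaCO3 poisoned with Pb(OAc)2, quinoline, EtOAc) gives the 1,1-dimethylallyl ether F6. Its [3,3] rearrangement in toluene at about 120 °C should place the prenyl group at C3' directly, and the route is rejoined at 17, so steps 10 and 11 are both replaced.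

Further compounds
F1 | step 7 | (4R)-4-benzyl-3-{[2-(allyloxy)-4-methoxyphenyl]acetyl}-1,3-oxazolidin-2-one | COc1ccc(CC(=O)N2[C@H](Cc3ccccc3)COC2=O)c(OCC=C)c1
F2 | step 7 | (4R)-4-benzyl-3-{(2R)-2-[2-(allyloxy)-4-methoxyphenyl]-3-(5-hydroxy-7-methoxy-2,2-dimethyl-4-oxo-4H-1,3-benzodioxin-6-yl)propanoyl}-1,3-oxazolidin-2-one | COc1ccc([C@@H](Cc2c(O)c3C(=O)OC(C)(C)Oc3cc2OC)C(=O)N2[C@H](Cc3ccccc3)COC2=O)c(OCC=C)c1
F3 | step 9 | 6-{(2R)-2-[2-(allyloxy)-4-methoxyphenyl]-3-hydroxypropyl}-5-hydroxy-7-methoxy-2,2-dimethyl-4H-1,3-benzodioxin-4-one | COc1ccc([C@@H](Cc2c(O)c3C(=O)OC(C)(C)Oc3cc2OC)CO)c(OCC=C)c1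
F4 | step 10 | (3R)-3-(2-hydroxy-4-methoxyphenyl)-5-methoxychromane carrying the fused 2,2-dimethyl-1,3-dioxin-4-one at C7–C8 | COc1ccc([C@@H]2COc3c4C(=O)OC(C)(C)Oc4cc(OC)c3C2)c(O)c1
F5 | step 10 | (3R)-3-{4-methoxy-2-[(2-methylbut-3-yn-2-yl)oxy]phenyl}-5-methoxychromane carrying the same fused dioxinone | COc1ccc([C@@H]2COc3c4C(=O)OC(C)(C)Oc4cc(OC)c3C2)c(OC(C)(C)C#C)c1
F6 | step 10 | (3R)-3-{4-methoxy-2-[(2-methylbut-3-en-2-yl)oxy]phenyl}-5-methoxychromane carrying the same fused dioxinone | COc1ccc([C@@H]2COc3c4C(=O)OC(C)(C)Oc4cc(OC)c3C2)c(OC(C)(C)C=C)c1
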